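Watch the gas.

all flasks: G 63 mM (held)

| flask | L | remark | time |
|---|---|---|---|
| north-east | 0.66 M | run made earlier |  |
| west | 1.5 M | run made earlier |  |
| flask | 0.99 M |  | 1.5 h |

| run | time / min | E / % | D / % |
|---|---|---|---|
| north-east | 5.00 | 5.4 | 2.7 |
| north-east | 15.0 | 15.6 | 13.5 |
| north-east | 25.0 | 26.0 | 24.2 |
| north-east | 40.0 | 41.8 | 39.6 |
| north-east | 50.0 | 52.8 | 50.1 |
| west | 5.00 | 2.4 | 1.5 |
| west | 15.0 | 6.7 | 6.1 |
| west | 25.0 | 12.2 | 10.8 |
| west | 40.0 | 18.4 | 17.8 |
| west | 50.0 | 24.2 | 22.4 |

(readings scatter by 0.3 percentage points)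

* the E and D together standing at 1.5 h, as a percentage of the L charged
* concentration of Z in solution at 1.5 h, in percent of saturation

- for E the D are counted in
- as a solid, counted per litre of solution: D
- at the start none of Z is dissolved
- steps that have been proposed: D <-> E; Z <-> J; L + Z -> E; E -> X; G <-> Z

I take the rate r of making E from the last reading of each run: E as a share of the charge, times the L charged, over the time.

r, north-east = 6.97 mM min⁻¹

r, west = 7.26 mM min⁻¹

The west run holds 2.27 times the L of the north-east run but makes E 1.04 times as fast. So I treat the passage of G into Z as the rate-limiting step and fold the flask into one number.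

N = r t / c = 0.634

Here t is the time and c the L charged. N, the transfer number, is the L that the gas passage can turn over in the time, per L charged. Below one, I read it as the share converted, so I expect the flask near 63.4 %.

Is one number enough? On the west run at 50.0 min, the north-east r gives 23.2 % against a reading of 24.2 %. That gap of 0.97 percentage points is small, though the scatter is 0.3 points, so r still drifts with L. With the west r, the flask gives 66.0 %. N holds no Z, and I give no figure for sat.

The forecast says 64 % and 10 %, on the ground “close to zero order in L, limited by gas transfer”.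

The flask gives 63.3 % and 1.95 %.

    D ⇌ E, rate k1*(cs1 - [E]) while solid is left; crystals form when [E] > cs1 (solubility = 12.0 mM, k = 0.0360 s⁻¹)
    Z ⇌ J (K = 120, k = 7.00 × 10⁻⁵ s⁻¹)
    L + Z → E (k = 0.270 L mol⁻¹ s⁻¹)
    E → X (k = 1.40 × 10⁻⁴ s⁻¹)
    G ⇌ Z, rate k5*(csat - [Z]) (kL = 0.00190 s⁻¹)

The forecast's y holds, and its sat stands 8.1 points too high. Now take the neighbouring flask, the same charge read at 6.0 h. There N = 2.53, so the gas passage offers more than the charge, and L is the limiting reagent. At that reading L stands at 0 %, E and D together at 96.0 %, and X at 4.02 %.

(The numbers in the tables are calculated for an exercise, and the scatter is random.)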